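## The problem

Compound 24 is an achiral triaryl ether made of three thymol-type rings. Ring A is a 2-isopropyl-4-methoxy-5-methylphenoxy group; ring B is a pentasubstituted benzene (B1 O–ring A, B2 CH3, B3 OCH3, B4 H, B5 isopropyl, B6 O–ring C); ring C is a 1,4-benzoquinone (Ca O–ring B, Cb CH3, Cc C=O, Cd H, Ce isopropyl, Cf C=O). There is no stereocentre, so nothing can be relayed and every selectivity question is regiochemical: which oxygen of each ring is etherified, and on which side of it the methyl and isopropyl groups lie. Both ether oxygens are crowded, with ortho substituents on both flanking rings, so neither C–O bond is an easy arylation. Ring B carries three oxygens that must be told apart (ether to ring A, methyl ether, ether to ring C). The quinone is an oxidant and a Michael acceptor with one open position (Cd) and will not survive bases, nucleophiles or organometallic reagents, while rings A and B are electron-rich hydroquinone ethers that are attacked by strong one-electron oxidants; the quinone should therefore appear in the last step, by mild oxidation of a hydroquinone. The feature that opens the key step lies in ring C: Ca(O)–Cb(CH3)–Cc(O) is the C3–C2–C1 unit of 2-methylcyclohexane-1,3-dione 11, and Cd(H)–Ce(isopropyl)–Cf(O) can come from a diene terminus and the two alkyne carbons of ynone 19, whose acetyl group is a latent oxygen, while the two spare CH2 groups of 11 leave as ethene.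

## Retrosynthesis

**Unmasking the quinone (24 ⇒ 23 ⇒ 22 ⇒ 21).** No skeletal bond is cut. Quinone 24 is traced to hydroquinone 23, 23 to its O-acetyl, O′-silyl derivative 22 (both groups fall in one methanolysis), and the Cf–O bond of 22 to the Cf–acetyl bond of ketone 21 by a Baeyer–Villiger shift. This is preferred to carrying an oxygen at Cf through the ring synthesis, because the group at Cf must first be an electron-withdrawing group for the cycloaddition and only afterwards an oxygen; an acetyl group is both in turn. The forward steps must spare rings A and B, which excludes ceric and similar one-electron oxidants at the end.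

**Ring C (21 ⇒ 15 + 19, through 20).** The Cd–Ce and Cf–Ca bonds are cut and a CH2–CH2 bridge is put back between Ca and Cd. The benzene ring thereby becomes bicyclo[2.2.2]octadiene 20, and 20 becomes silyloxydiene 15 and ynone 19. Two neighbouring cuts were weighed.
- Cutting the B6–O–Ca bond as an attack of the phenoxide of 10 on a halogenated quinone would be shorter. It asks a hindered, easily oxidised phenoxide to add to an oxidant, and at the halogen-bearing carbon rather than at the open one.
- An open-chain 1-aryloxy-3-silyloxydiene would aromatise after cycloaddition by losing the aryloxy group, the one group that must stay.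

In 20 the aryloxy group sits at a bridgehead and cannot leave, so the only way to a benzene is loss of ethene. The precursors are simpler by a whole aromatic ring: 15 is a cyclohexenone derivative and 19 has seven carbons. The forward reaction needs one regiochemistry and enough dienophile reactivity.

**The B6–O–Ca ether (15 ⇒ 13 ⇒ 10 + 12; 12 ⇒ 11; 19 ⇒ 16).** Diene 15 is the kinetic silyl dienol ether of enone 13. The ether bond of 13 is cut at Ca as a vinylogous ester bond, giving phenol 10 and chloroenone 12, the vinylogous acid chloride of dione 11. The crowded ether is thus made by addition–elimination at an sp2 carbon that is not yet aromatic, not by arylating a phenol flanked by two ortho groups. Ynone 19 is the acetylation product of alkyne 16. The forward steps need O-attack of a hindered phenoxide and enolisation of 13 on the α′ side.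

**The A–O–B1 ether (10 ⇒ 9 ⇒ 8 + 6; 8 ⇒ 7 ⇒ 6).** Ring B is phenol 6 with one more oxygen at its only free ortho position, and ring A is phenol 6 itself. The B1–O bond is therefore cut: benzyl ether 9 comes from aryl iodide 8 and phenol 6, and 8 from 6 by ortho-iodination (7) and benzylation. Cutting on the ring A side would need a ring B catechol monoether and a ring A halide, which is longer. Going through a ring B hydroquinone would need two free hydroxyl groups to be told apart by methylation. Here both methoxy groups are already in place and the B6 oxygen is the phenol oxygen of 6. The price is one copper-catalysed coupling to a tri-ortho-substituted diaryl ether.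

**Phenol 6 (6 ⇒ 3 ⇒ 2 ⇒ 1).** The C–O bond para to the methoxy group is cut. Carvacrol 1 has its hydroxyl group next to the methyl group, exactly where rings A and B carry OCH3; after methylation (2) the position para to the methoxy group, which is ortho to isopropyl, is the one that bromination (3) and ipso-hydroxylation address. A hydroquinone precursor would be shorter but would again require selective monomethylation.

## Roads not taken

**Alternative 1:** Ring A is built last by a Robinson annulation. Numbering ring A from its methoxy carbon as C1 (ether carbon C4), the cuts are C4–C5 and C2–C3. The enolate of aryloxymethyl ketone A1 adds to enone A2 (Michael addition), and the methyl ketone then condenses with the isopropyl ketone to give cyclohexenone A3.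
- Merit: the crowded A–O–B1 ether is made as an alkyl aryl ether by simple O-alkylation before ring A exists. In this respect it is better than the chosen plan, which needs a hindered copper coupling (step 6).
- Weak points: A3 is two hydrogens short of a phenol and has its aryloxy group γ to the carbonyl, so it can aromatise without any oxidant by expelling the ring B phenoxide, destroying the ether just made. The aldol closure is onto a ketone flanked by isopropyl and the aryloxy-bearing carbon, and a competing closure from the isopropyl methine is possible. A2 polymerises under base. Two stereocentres are made only to be erased. Dehydrogenation, O-methylation and debenzylation follow.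
- Comparison: it answers only the A–B half; ring C and the quinone remain. Against the easier ether bond, the chosen plan sets that both halves of the A–B ether come from one phenol 6, with no aromatisation step in which the ether can be lost.

**Alternative 2:** Ring B is assembled by a Dötz benzannulation, cutting B3–B4, B5–B6 and B6–B1. Alkenyl(methoxy)carbene chromium complex A4, alkyne 16 and one carbonyl ligand combine to phenol A5, which is identical with 10.
- Merits: the terminal alkyne places isopropyl next to the new hydroxyl group, B3 arrives as the methyl ether and B6 as the free phenol, so no protecting group and no selective methylation are needed. The A–O–B1 ether is carried in as an enol ether of phenol 6, so the hindered arylation is avoided. On paper this is the better answer to the A–B problem, and about level in step count with steps 4 to 7.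
- Weak points: stoichiometric chromium. The β-aryloxyalkenyl metal precursor of A4 can fragment by loss of aryloxide. Alkenylcarbene complexes with a β-donor are less electrophilic and prone to side channels (cyclopentannulation, furan formation). Oxidative removal of chromium threatens the electron-rich product A5.
- Comparison: it would replace steps 4 to 7 only; ring C would still be built as in the chosen plan. The chosen plan pays one protecting group and one hard coupling, and in exchange uses catalytic copper and reactions of mapped scope.

**Alternative 3:** Ring B is built by a Robinson annulation and aromatised afterwards, cutting B2–B3 and B4–B5. Enamine A7 adds to α-aryloxy enone A6, and the α′-carbon of the ketone then condenses with the aldehyde to give cyclohexenone A8.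
- Merits: all six carbons and all three oxygens of ring B are placed in one annulation, and the A–O–B1 ether is again an enol ether made from phenol 6 without arylation.
- Weak points: A8 must be dehydrogenated, but a 4-methoxycyclohexenone aromatises more easily by β-elimination of its methoxy group, which would delete the B3 oxygen. A6 is a β-substituted, α-oxygenated and therefore deactivated acceptor. A7 is a labile enamine whose nucleophilic carbon carries the methoxy group. Three stereocentres are created and then destroyed.
- Comparison: like alternative 1, it trades a difficult but redox-neutral coupling for an aromatisation that can go the wrong way, and leaves ring C open. The chosen plan forms its new benzene ring by loss of ethene, a step in which no heteroatom substituent can be lost.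

Key step: step 12

## Route

Remark: 24 has no stereocentre. The only chiral compound, adduct 20, is racemic, and its two bridgehead centres are tied to each other by the bicycle, so its SMILES carries no descriptors.
Remark: in the step lines "ArO" stands for the ring A–ring B aryloxy group 6-isopropyl-2-(2-isopropyl-4-methoxy-5-methylphenoxy)-4-methoxy-3-methylphenoxy; the compound list gives full names.

Step 1
Reactants: 1 carvacrol (5-isopropyl-2-methylphenol)
Product: 2 4-isopropyl-2-methoxy-1-methylbenzene (carvacrol methyl ether)
Conditions: MeI, K2CO3, acetone, reflux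
Reagents that add atoms: iodomethane, CI
Why: Williamson O-methylation of a phenoxide; this methoxy group becomes the ring A methoxy and, through 6, the B3 methoxy, so no hydroquinone oxygens have to be differentiated later.

Step 2
Reactants: 2 4-isopropyl-2-methoxy-1-methylbenzene
Product: 3 1-bromo-2-isopropyl-4-methoxy-5-methylbenzene
Conditions: NBS, MeCN, 0 °C → rt
Reagents that add atoms: N-bromosuccinimide, O=C1CCC(=O)N1Br
Why: Electrophilic aromatic bromination para to the methoxy group; the only other activated site lies between methoxy and isopropyl and is shielded.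

Step 3
Reactants: 3 1-bromo-2-isopropyl-4-methoxy-5-methylbenzene
Product: 6 2-isopropyl-4-methoxy-5-methylphenol, via aryllithium 4 (not isolated), via lithium aryltrimethoxyborate 5 (not isolated)
Conditions: n-BuLi, THF, −78 °C; B(OMe)3, −78 °C → rt; AcOH, 30% H2O2, 0 °C → rt
Reagents that add atoms: hydrogen peroxide, OO
Why: Bromine–lithium exchange, borylation and oxidative aryl shift from boron to oxygen (ipso-hydroxylation of an arylboronate), a standard route from aryl bromide to phenol that fixes the hydroxyl group at the brominated carbon.

Step 4
Reactants: 6 2-isopropyl-4-methoxy-5-methylphenol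
Product: 7 2-iodo-6-isopropyl-4-methoxy-3-methylphenol
Conditions: NIS, TsOH·H2O (cat.), dry MeCN, 0 °C, dark
Reagents that add atoms: N-iodosuccinimide, O=C1CCC(=O)N1I
Why: Electrophilic iodination at the only free position ortho to the hydroxyl group; the other open site is ortho to the weaker methoxy donor and lies between methoxy and isopropyl.

Step 5
Reactants: 7 2-iodo-6-isopropyl-4-methoxy-3-methylphenol
Product: 8 2-(benzyloxy)-3-iodo-1-isopropyl-5-methoxy-4-methylbenzene
Conditions: BnBr, K2CO3, DMF, 50 °C
Reagents that add atoms: benzyl bromide, BrCc1ccccc1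
Why: Williamson benzylation; it masks the future B6 oxygen so that the copper step does not meet a free ortho-iodophenol, and benzyl can later be removed without acid or oxidant.

Step 6
Reactants: 8 2-(benzyloxy)-3-iodo-1-isopropyl-5-methoxy-4-methylbenzene; 6 2-isopropyl-4-methoxy-5-methylphenol
Product: 9 2-(benzyloxy)-1-isopropyl-3-(2-isopropyl-4-methoxy-5-methylphenoxy)-5-methoxy-4-methylbenzene
Conditions: CuI (10 mol %), picolinic acid (20 mol %), K3PO4, DMSO, 100 °C, Ar
Reagents that add atoms: none
Why: Ullmann-type copper-catalysed O-arylation of phenol 6 by aryl iodide 8, using the picolinic acid/K3PO4/DMSO system established for ortho-substituted phenols and 2,6-disubstituted aryl iodides; air is excluded to suppress oxidative coupling of the electron-rich phenol.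

Step 7
Reactants: 9 2-(benzyloxy)-1-isopropyl-3-(2-isopropyl-4-methoxy-5-methylphenoxy)-5-methoxy-4-methylbenzene
Product: 10 6-isopropyl-2-(2-isopropyl-4-methoxy-5-methylphenoxy)-4-methoxy-3-methylphenol (ArOH)
Conditions: H2 (1 atm), Pd/C, EtOAc–EtOH, rt
Reagents that add atoms: none
Why: Hydrogenolysis of the benzyl aryl ether on palladium; diaryl and methyl ethers are untouched.

Step 8
Reactants: 11 2-methylcyclohexane-1,3-dione
Product: 12 3-chloro-2-methylcyclohex-2-en-1-one
Conditions: (COCl)2, DMF (cat.), CH2Cl2, 0 °C → rt
Reagents that add atoms: oxalyl chloride, O=C(Cl)C(=O)Cl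
Why: Conversion of the enol of a cyclic 1,3-dione into its vinylogous acid chloride, a known preparation of this compound; the dione is symmetric, so only one chloroenone can form.

Step 9
Reactants: 10 ArOH; 12 3-chloro-2-methylcyclohex-2-en-1-one
Product: 13 3-(ArO)-2-methylcyclohex-2-en-1-one
Conditions: Cs2CO3, DMF, 60 °C
Reagents that add atoms: none
Why: Addition–elimination (vinylogous acyl substitution) of the phenoxide at the β-carbon of the chloroenone; the phenoxide can react only at oxygen because both ortho positions and the para position are substituted.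

Step 10
Reactants: 13 3-(ArO)-2-methylcyclohex-2-en-1-one
Product: 15 tert-butyldimethylsilyl dienol ether 5-(ArO)-6-methyl-1-(silyloxy)cyclohexa-1,5-diene, via lithium dienolate 14 (not isolated)
Conditions: LiN(iPr)2, THF, −78 °C; TBSCl, DMPU, −78 °C → rt
Reagents that add atoms: tert-butyldimethylsilyl chloride, CC(C)(C)[Si](C)(C)Cl
Why: Kinetic α′-deprotonation of a vinylogous ester gives the cross-conjugated dienolate, which is silylated on oxygen; this is the known behaviour of 3-alkoxycyclohexenones at low temperature and it places the methyl group between the two oxygens of the diene.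

Step 11
Reactants: 16 3-methylbut-1-yne
Product: 19 5-methylhex-3-yn-2-one, via lithium acetylide 17 (not isolated), via tetrahedral adduct 18 (not isolated)
Conditions: n-BuLi, THF, −78 °C; MeC(O)N(OMe)Me, −78 → 0 °C; 1 M HCl
Reagents that add atoms: N-methoxy-N-methylacetamide, CC(=O)N(C)OC
Why: Acylation of a lithium acetylide by an N-methoxy-N-methylamide; the chelated adduct resists a second addition and releases the ynone only on acidic work-up.

Step 12
Reactants: 15 tert-butyldimethylsilyl dienol ether; 19 5-methylhex-3-yn-2-one
Product: 21 1-[2-(ArO)-4-(tert-butyldimethylsilyloxy)-6-isopropyl-3-methylphenyl]ethan-1-one, via bicyclooctadiene adduct 20 (not isolated)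
Conditions: 19 (5 equiv), o-xylene, BHT (cat.), sealed tube, 170 °C
Reagents that add atoms: none
Why: Thermal (4+2) cycloaddition of the electron-rich diene 15 (a cyclic 1-aryloxy-3-silyloxybutadiene) with the electron-poor alkyne of 19, followed in the same vessel by retro-(4+2) loss of ethene from 20; this is the Alder–Rickert reaction, known for 1-alkoxy- and 2-silyloxycyclohexa-1,3-dienes with acetylenic ketones and esters, including dienes derived from 2-methylcyclohexane-1,3-dione. Ring C is closed by an intermolecular, concerted but asynchronous cycloaddition in which Cd–Ce forms ahead of Cf–Ca, and it becomes a benzene only when the CH2–CH2 bridge is expelled. Regiochemistry is the one selectivity required: the silyloxy group at Cc and the aryloxy group at Ca both raise the HOMO coefficient at the unsubstituted terminus Cd, which bonds to the β-carbon of the ynone (Ce, isopropyl), so that the acyl-bearing carbon Cf joins Ca. Sterics agree, since the isopropyl-bearing carbon meets the CH terminus. No stereocentre survives, because the two bridgehead centres of racemic 20 become sp2 carbons. The aryloxy group of 20 sits at a bridgehead and cannot be eliminated, so ethene loss is the only path to an arene and the B6–O–Ca ether is kept. Excess ynone, a sealed tube and a radical inhibitor are used because the β-branched ynone is a slow dienophile.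

Step 13
Reactants: 21 1-[2-(ArO)-4-(tert-butyldimethylsilyloxy)-6-isopropyl-3-methylphenyl]ethan-1-one
Product: 22 2-(ArO)-4-(tert-butyldimethylsilyloxy)-6-isopropyl-3-methylphenyl acetate
Conditions: mCPBA, CH2Cl2, 0 °C → rt, dark
Reagents that add atoms: 3-chloroperoxybenzoic acid, OOC(=O)c1cccc(Cl)c1
Why: Baeyer–Villiger oxidation; the aryl group, with silyloxy para and aryloxy ortho to Cf, migrates in preference to methyl, and the ketone is twisted out of conjugation by its two ortho groups, which keeps it electrophilic.

Step 14
Reactants: 22 2-(ArO)-4-(tert-butyldimethylsilyloxy)-6-isopropyl-3-methylphenyl acetate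
Product: 23 3-(ArO)-5-isopropyl-2-methylbenzene-1,4-diol
Conditions: K2CO3, MeOH (degassed), rt, Ar; then aq. NH4Cl
Reagents that add atoms: none
Why: Base-mediated methanolysis removes the aryl acetate and cleaves the phenolic silyl ether (aryl silyl ethers, unlike alkyl ones, fall to K2CO3 in methanol); air is excluded to prevent autoxidation of the hydroquinone in base.

Step 15
Reactants: 23 3-(ArO)-5-isopropyl-2-methylbenzene-1,4-diol
Product: 24 3-(ArO)-5-isopropyl-2-methylcyclohexa-2,5-diene-1,4-dione (target)
Conditions: Ag2O, MgSO4, Et2O, rt
Reagents that add atoms: none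
Why: Two-electron oxidation of a hydroquinone to the 1,4-benzoquinone by Ag2O under neutral, anhydrous conditions; rings A and B carry no free hydroxyl group and are inert to this oxidant.

## Compound list

1 | carvacrol (5-isopropyl-2-methylphenol) | Cc1ccc(C(C)C)cc1O | starting material
2 | 4-isopropyl-2-methoxy-1-methylbenzene (carvacrol methyl ether) | COc1cc(C(C)C)ccc1C | intermediate
3 | 1-bromo-2-isopropyl-4-methoxy-5-methylbenzene | COc1cc(C(C)C)c(Br)cc1C | intermediate
4 | (2-isopropyl-4-methoxy-5-methylphenyl)lithium | [Li]c1cc(C)c(OC)cc1C(C)C | intermediate (not isolated)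
5 | lithium (2-isopropyl-4-methoxy-5-methylphenyl)trimethoxyborate | [Li+].COc1cc(C(C)C)c(cc1C)[B-](OC)(OC)OC | intermediate (not isolated)
6 | 2-isopropyl-4-methoxy-5-methylphenol | COc1cc(C(C)C)c(O)cc1C | intermediate
7 | 2-iodo-6-isopropyl-4-methoxy-3-methylphenol | COc1cc(C(C)C)c(O)c(I)c1C | intermediate
8 | 2-(benzyloxy)-3-iodo-1-isopropyl-5-methoxy-4-methylbenzene | COc1cc(C(C)C)c(OCc2ccccc2)c(I)c1C | intermediate
9 | 2-(benzyloxy)-1-isopropyl-3-(2-isopropyl-4-methoxy-5-methylphenoxy)-5-methoxy-4-methylbenzene | COc1cc(C(C)C)c(Oc2c(C)c(OC)cc(C(C)C)c2OCc2ccccc2)cc1C | intermediate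
10 | 6-isopropyl-2-(2-isopropyl-4-methoxy-5-methylphenoxy)-4-methoxy-3-methylphenol | COc1cc(C(C)C)c(Oc2c(C)c(OC)cc(C(C)C)c2O)cc1C | intermediate
11 | 2-methylcyclohexane-1,3-dione | CC1C(=O)CCCC1=O | starting material
12 | 3-chloro-2-methylcyclohex-2-en-1-one | CC1=C(Cl)CCCC1=O | intermediate
13 | 3-[6-isopropyl-2-(2-isopropyl-4-methoxy-5-methylphenoxy)-4-methoxy-3-methylphenoxy]-2-methylcyclohex-2-en-1-one | CC1=C(Oc2c(C(C)C)cc(OC)c(C)c2Oc2cc(C)c(OC)cc2C(C)C)CCCC1=O | intermediate
14 | lithium 5-[6-isopropyl-2-(2-isopropyl-4-methoxy-5-methylphenoxy)-4-methoxy-3-methylphenoxy]-6-methylcyclohexa-1,5-dien-1-olate | [Li+].CC1=C(Oc2c(C(C)C)cc(OC)c(C)c2Oc2cc(C)c(OC)cc2C(C)C)CCC=C1[O-] | intermediate (not isolated)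
15 | tert-butyl({5-[6-isopropyl-2-(2-isopropyl-4-methoxy-5-methylphenoxy)-4-methoxy-3-methylphenoxy]-6-methylcyclohexa-1,5-dien-1-yl}oxy)dimethylsilane | CC1=C(Oc2c(C(C)C)cc(OC)c(C)c2Oc2cc(C)c(OC)cc2C(C)C)CCC=C1O[Si](C)(C)C(C)(C)C | intermediate
16 | 3-methylbut-1-yne | CC(C)C#C | starting material
17 | (3-methylbut-1-yn-1-yl)lithium | [Li]C#CC(C)C | intermediate (not isolated)
18 | lithium 2-[methoxy(methyl)amino]-5-methylhex-3-yn-2-olate | [Li+].CC(C)C#CC(C)([O-])N(C)OC | intermediate (not isolated)
19 | 5-methylhex-3-yn-2-one | CC(C)C#CC(C)=O | intermediate
20 | 1-{5-[(tert-butyldimethylsilyl)oxy]-3-isopropyl-1-[6-isopropyl-2-(2-isopropyl-4-methoxy-5-methylphenoxy)-4-methoxy-3-methylphenoxy]-6-methylbicyclo[2.2.2]octa-2,5-dien-2-yl}ethan-1-one (racemic) | CC(=O)C1=C(C(C)C)C2CCC1(Oc3c(C(C)C)cc(OC)c(C)c3Oc3cc(C)c(OC)cc3C(C)C)C(C)=C2O[Si](C)(C)C(C)(C)C | intermediate (not isolated)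
21 | 1-{4-[(tert-butyldimethylsilyl)oxy]-6-isopropyl-2-[6-isopropyl-2-(2-isopropyl-4-methoxy-5-methylphenoxy)-4-methoxy-3-methylphenoxy]-3-methylphenyl}ethan-1-one | CC(=O)c1c(C(C)C)cc(O[Si](C)(C)C(C)(C)C)c(C)c1Oc1c(C(C)C)cc(OC)c(C)c1Oc1cc(C)c(OC)cc1C(C)C | intermediate
22 | 4-[(tert-butyldimethylsilyl)oxy]-6-isopropyl-2-[6-isopropyl-2-(2-isopropyl-4-methoxy-5-methylphenoxy)-4-methoxy-3-methylphenoxy]-3-methylphenyl acetate | CC(=O)Oc1c(C(C)C)cc(O[Si](C)(C)C(C)(C)C)c(C)c1Oc1c(C(C)C)cc(OC)c(C)c1Oc1cc(C)c(OC)cc1C(C)C | intermediate
23 | 5-isopropyl-3-[6-isopropyl-2-(2-isopropyl-4-methoxy-5-methylphenoxy)-4-methoxy-3-methylphenoxy]-2-methylbenzene-1,4-diol | Cc1c(O)cc(C(C)C)c(O)c1Oc1c(C(C)C)cc(OC)c(C)c1Oc1cc(C)c(OC)cc1C(C)C | intermediate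
24 | 5-isopropyl-3-[6-isopropyl-2-(2-isopropyl-4-methoxy-5-methylphenoxy)-4-methoxy-3-methylphenoxy]-2-methylcyclohexa-2,5-diene-1,4-dione | COc1cc(C(C)C)c(Oc2c(C)c(OC)cc(C(C)C)c2OC2=C(C)C(=O)C=C(C(C)C)C2=O)cc1C | target

## Step count and risk

Total: 15 steps. Longest linear sequence: 13 steps (steps 1–7, 9, 10, 12–15); steps 8 and 11 are one-step side branches.

**Step 12 (key step).** The cycloaddition may be too slow at temperatures the diene tolerates. A singly activated, β-branched alkyne has to bond to a fully substituted diene terminus that carries a very large aryloxy group. During long heating, desilylation of the dienol ether back to the enone and oligomerisation of the ynone can overtake the cycloaddition. Fallback: leave the cycloaddition and make the B6–O–Ca bond on a preformed quinone. It sets out from 6 and 10. Bromination of 6 (NBS, MeCN) gives 2-bromo-6-isopropyl-4-methoxy-3-methylphenol F1. Oxidative demethylation with (NH4)2Ce(NO3)6 in aqueous MeCN gives 2-bromo-6-isopropyl-3-methylcyclohexa-2,5-diene-1,4-dione F2. Addition–elimination of the phenoxide of 10 at the bromine-bearing carbon (Cs2CO3, MeCN, 0 °C) comes back to the route at 24. This is held in reserve because the hindered phenoxide may be oxidised by the quinone or add at the open ring position.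

**Step 6.** Reaction at the di-ortho-substituted iodide may be slow, so that reduction of the C–I bond or oxidative self-coupling of phenol 6 takes over. Fallback: reverse the polarity and use a metal-free aryl transfer from trivalent iodine. It sets out from 2 and 8. Arene 2 with I2, mCPBA and TsOH·H2O in CH2Cl2 gives bis(2-isopropyl-4-methoxy-5-methylphenyl)iodonium 4-methylbenzenesulfonate F3. Iodide 8 is hydroxylated (KOH, Pd2(dba)3, di-tert-butyl(2′,4′,6′-triisopropylbiphenyl-2-yl)phosphine, dioxane–H2O, 100 °C) to 2-(benzyloxy)-3-isopropyl-5-methoxy-6-methylphenol F4. The potassium salt of F4 (KOtBu, THF) is arylated by F3 at rt to 40 °C, a ligand coupling that tolerates ortho substituents on both partners, and the route is rejoined at 9.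

**Step 9.** O-attack may be slow because the β-carbon of 12 carries an α-methyl neighbour and the phenoxide of 10 has two ortho groups; base-induced self-condensation of the chloroenone would then compete. Fallback: replace addition–elimination by a palladium-catalysed C–O coupling. It sets out from 11 and 10. Dione 11 with Tf2O and pyridine gives 2-methyl-3-oxocyclohex-1-en-1-yl trifluoromethanesulfonate F5. F5 is coupled with 10 (Pd2(dba)3, 2-(di-tert-butylphosphino)biphenyl, K3PO4, toluene, 100 °C), the known aryl enol ether synthesis from enol triflates and phenols, and the route is rejoined at 13.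

**Step 13.** Peracid addition to the hindered ketone may be slower than electrophilic oxidation of the electron-rich rings A and B, giving over-oxidation in place of the aryl shift. Fallback: carry a formyl group in place of the acetyl group, since aryl aldehydes rearrange far more easily. It sets out from 16 and 15 and needs nothing from steps 11 and 12.
- Acetylide 17 is formylated with DMF to lithium 1-(dimethylamino)-4-methylpent-2-yn-1-olate F6, and a reverse quench into aqueous KH2PO4 gives 4-methylpent-2-ynal F7.
- Alder–Rickert reaction of 15 with F7 gives the bicyclic adduct 5-(tert-butyldimethylsilyloxy)-3-isopropyl-1-(ArO)-6-methylbicyclo[2.2.2]octa-2,5-diene-2-carbaldehyde F8, and after ethene loss 4-(tert-butyldimethylsilyloxy)-6-isopropyl-2-(ArO)-3-methylbenzaldehyde F9.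
- mCPBA (Dakin-type Baeyer–Villiger oxidation) gives 4-(tert-butyldimethylsilyloxy)-6-isopropyl-2-(ArO)-3-methylphenyl formate F10.
- K2CO3 in MeOH rejoins the route at 23.

## Further compounds

F1 | step 12 | 2-bromo-6-isopropyl-4-methoxy-3-methylphenol | COc1cc(C(C)C)c(O)c(Br)c1C
F2 | step 12 | 2-bromo-6-isopropyl-3-methylcyclohexa-2,5-diene-1,4-dione | CC1=C(Br)C(=O)C(C(C)C)=CC1=O
F3 | step 6 | bis(2-isopropyl-4-methoxy-5-methylphenyl)iodonium 4-methylbenzenesulfonate | COc1cc(C(C)C)c([I+]c2cc(C)c(OC)cc2C(C)C)cc1C.Cc1ccc(cc1)S(=O)(=O)[O-]
F4 | step 6 | 2-(benzyloxy)-3-isopropyl-5-methoxy-6-methylphenol | COc1cc(C(C)C)c(OCc2ccccc2)c(O)c1C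
F5 | step 9 | 2-methyl-3-oxocyclohex-1-en-1-yl trifluoromethanesulfonate | CC1=C(OS(=O)(=O)C(F)(F)F)CCCC1=O
F6 | step 13 | lithium 1-(dimethylamino)-4-methylpent-2-yn-1-olate | [Li+].CC(C)C#CC([O-])N(C)C
F7 | step 13 | 4-methylpent-2-ynal | CC(C)C#CC=O
F8 | step 13 | 5-[(tert-butyldimethylsilyl)oxy]-3-isopropyl-1-[6-isopropyl-2-(2-isopropyl-4-methoxy-5-methylphenoxy)-4-methoxy-3-methylphenoxy]-6-methylbicyclo[2.2.2]octa-2,5-diene-2-carbaldehyde (racemic) | O=CC1=C(C(C)C)C2CCC1(Oc3c(C(C)C)cc(OC)c(C)c3Oc3cc(C)c(OC)cc3C(C)C)C(C)=C2O[Si](C)(C)C(C)(C)C
F9 | step 13 | 4-[(tert-butyldimethylsilyl)oxy]-6-isopropyl-2-[6-isopropyl-2-(2-isopropyl-4-methoxy-5-methylphenoxy)-4-methoxy-3-methylphenoxy]-3-methylbenzaldehyde | O=Cc1c(C(C)C)cc(O[Si](C)(C)C(C)(C)C)c(C)c1Oc1c(C(C)C)cc(OC)c(C)c1Oc1cc(C)c(OC)cc1C(C)C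
F10 | step 13 | 4-[(tert-butyldimethylsilyl)oxy]-6-isopropyl-2-[6-isopropyl-2-(2-isopropyl-4-methoxy-5-methylphenoxy)-4-methoxy-3-methylphenoxy]-3-methylphenyl formate | O=COc1c(C(C)C)cc(O[Si](C)(C)C(C)(C)C)c(C)c1Oc1c(C(C)C)cc(OC)c(C)c1Oc1cc(C)c(OC)cc1C(C)C
A1 | alternative 1 | 1-[2-(benzyloxy)-3-isopropyl-5-methoxy-6-methylphenoxy]-3-methylbutan-2-one | CC(C)C(=O)COc1c(C)c(OC)cc(C(C)C)c1OCc1ccccc1
A2 | alternative 1 | 3-methylbut-3-en-2-one | CC(=C)C(C)=O
A3 | alternative 1 | 4-[2-(benzyloxy)-3-isopropyl-5-methoxy-6-methylphenoxy]-3-isopropyl-6-methylcyclohex-2-en-1-one (racemic, one diastereomer as written) | C[C@H]1C[C@@H](Oc2c(C)c(OC)cc(C(C)C)c2OCc2ccccc2)C(C(C)C)=CC1=O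
A4 | alternative 2 | pentacarbonyl[(E)-3-(2-isopropyl-4-methoxy-5-methylphenoxy)-1-methoxy-2-methylprop-2-en-1-ylidene]chromium | COC(=[Cr])/C(C)=C/Oc1cc(C)c(OC)cc1C(C)C.[C-]#[O+].[C-]#[O+].[C-]#[O+].[C-]#[O+].[C-]#[O+]
A5 | alternative 2 | 6-isopropyl-2-(2-isopropyl-4-methoxy-5-methylphenoxy)-4-methoxy-3-methylphenol (identical with 10) | COc1cc(C(C)C)c(Oc2c(C)c(OC)cc(C(C)C)c2O)cc1C
A6 | alternative 3 | (Z)-3-(2-isopropyl-4-methoxy-5-methylphenoxy)-6-methylhept-2-en-4-one | C/C=C(\Oc1cc(C)c(OC)cc1C(C)C)C(=O)CC(C)C
A7 | alternative 3 | 1-[(E)-2-methoxyethenyl]pyrrolidine | CO/C=C/N1CCCC1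
A8 | alternative 3 | 2-isopropyl-6-(2-isopropyl-4-methoxy-5-methylphenoxy)-4-methoxy-5-methylcyclohex-2-en-1-one (racemic, one diastereomer as written) | CO[C@@H]1C=C(C(C)C)C(=O)[C@H](Oc2cc(C)c(OC)cc2C(C)C)[C@H]1C
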